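The ratio of partner charged to substrate and other conformer together (the pool) in this flask was 86.4 %, and I began from it because the last noon reading, 49.8 %, stood lower.

| flask | substrate | partner | other conformer | temperature | remark | time |
|---|---|---|---|---|---|---|
| noon | 0.80 M | 0.76 M | 0.080 M | 70 °C | the very flask that is asked about, followed so far |  |
| spring | 0.80 M | 0.76 M | 0.12 M | 70 °C | run made earlier |  |
| flask | 0.80 M | 0.760 M | 0.0800 M | 70 °C |  | 8.0 d |

| run | time / d | target / % |
|---|---|---|
| noon | 1.04 | 35.2 |
| noon | 2.00 | 42.4 |
| noon | 3.00 | 45.6 |
| noon | 4.00 | 45.6 |
| noon | 5.00 | 48.2 |
| noon | 6.00 | 49.8 |
| spring | 0.250 | 16.6 |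
| spring | 0.625 | 28.7 |
| spring | 1.25 | 36.5 |
| spring | 2.08 | 41.2 |
| spring | 2.50 | 42.7 |
| spring | 4.00 | 45.2 |

(readings scatter by 1 percentage point)

- epsilon: at 8.0 d add partner, 50.0 % of the amount charged, then wait 15 d
- beta: at 8.0 d take out 90 % of the target then present, then wait 15 d
- zeta: change nothing and wait 15 d more
- alpha: at 8.0 d raise the temperature by 20 K, then wait 15 d

- what is taken out of target is counted as made
- the numbers in the tables scatter with a standard deviation of 1 percentage point
- the earlier runs do not show what temperature does; that part of a forecast is a guess
- additions bring no volume worth counting

- target, in percent of the substrate and other conformer together first charged, at 8.0 d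
- which option adds most target ("none" when 2 percentage points or less is all one gets) (epsilon / beta / zeta / alpha / none)
- target present, with what was taken out counted in, in percent of the substrate and other conformer together first charged, after zeta
- target present, with what was taken out counted in, in percent of the substrate and other conformer together first charged, after alpha

At 4.00 d the noon run held 0.401 M of target and the spring run 0.416 M, although spring had 0.0400 M more pool, so I took partner, not pool, as the limiting reagent. I assumed that an unseen path also took partner and pool one for one. The last noon reading then gave target made per partner charged, which I called the coupling ratio, as 57.7 %.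

I turned the question round: what would make every option useless? On that assumption, further target in this flask was the coupling ratio times the smaller of free partner and free pool, so a gain above 2 percentage points needed at least 3.5 points of either, counted on the pool. Once partner ran low, free pool stood near 13.6 %, clear of that mark. The added 0.380 M of partner exceeded the free pool of 0.120 M, so control crossed to the pool, and I reckoned epsilon at 7.9 points. The noon run gained 4.2 points over its last 3.00 d, but I did not extend that gain over the wait: on my assumption, waiting added the coupling ratio times the partner still free, and the readings did not give that amount. So my estimate for waiting stayed open, and I put target at 8.0 d close to the last reading.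

The forecast gave 51.5 %, epsilon as best, 60 % after waiting and 68 % after heating, holding that “Adding partner helps under either mechanism”.

The flask gave 49.3 %, and epsilon added 8.4 points against my 7.9 points. Free partner stood at 1.69 % of its charge at 8.00 d. The coupling ratio turns that into 0.84 points of further target, and waiting added 0.78 points, ending at 50.0 %, while heating ended at 50.3 %.

    substrate ⇌ other conformer (K = 0.250, k = 0.114 h⁻¹, Ea = 109 kJ mol⁻¹, ΔH = −35.0 kJ mol⁻¹)
    substrate + partner → target (k = 0.0646 L mol⁻¹ h⁻¹, Ea = 85.0 kJ mol⁻¹)
    partner + other conformer → isomer of the product (k = 0.221 L mol⁻¹ h⁻¹, Ea = 77.0 kJ mol⁻¹)
    (constants at 70 °C)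

For the neighbour with 0.46 M of partner, the coupling ratio gave 30.1 % of target. That neighbour gave 29.9 %, with 0.022 % of its partner left.

The runs come from a simulation on assumed constants; noise was put on by code.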